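**Retrosynthetic overview**

1. Target 26 comes from 25 by 1,2-reduction of a C4 formyl group, so C11 is carried as CHO until the last step. The O10 coumarate and the O1 (S)-3-methylpentanoate are attached by acylation of alcohol 20 and lactol 14.
2. Lactol 14 comes from cyclopentenol 10 and triformylmethane 11. The dihydropyran C1–O2–C3=C4–C5–C9 grows out of the cyclobutane C1–C9–C5–C4 of a [2+2] photoadduct by retro-aldol cleavage of C1–C4 and re-closure through O2 (de Mayo cascade), which also sets C5 and C9.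
3. Enabling feature: the acetal carbon C1 and the enol ether C3=C4 bearing C11 make the pyran the cyclic enol hemiacetal of a 1,5-dialdehyde with a third formyl-level carbon on C4. Once C1 and C4 are joined in a four-membered ring, C1–OH and the C4 formyl groups are an aldol pair.
4. Cyclopentenol 10 comes from cyclopent-2-en-1-one by hydroxymethylation (C10), CBS reduction (C7), anti epoxidation (C8–O) and selenide/selenoxide transposition of the alkene to C5=C9.
5. Ring order: cyclopentane (purchased), then cyclobutane (transient), then dihydropyran (two-atom ring expansion).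

Key step: step 7

Remark: iridoid numbering is used for the core (C1 acetal carbon, O2, C3=C4, ring-fusion carbons C5 and C9, C6, C7, C8, C10 = CH2O on C8, C11 = carbon on C4); triformylmethane is taken as a commercial reagent.

**Route**

Step 1
Reactants: 1 cyclopent-2-en-1-one; 2 formaldehyde
Product: 3 2-(hydroxymethyl)cyclopent-2-en-1-one
Conditions: aq. HCHO (37%), PBu3 (10 mol %), CHCl3–MeOH, rt
Reagents that add atoms: none
Why: Morita–Baylis–Hillman hydroxymethylation, in which conjugate addition of the phosphine gives an enolate that traps formaldehyde at C2 and eliminates the phosphine; no stereocenter is formed.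

Step 2
Reactants: 3 2-(hydroxymethyl)cyclopent-2-en-1-one
Product: 4 2-{[(triethylsilyl)oxy]methyl}cyclopent-2-en-1-one
Conditions: TESCl, imidazole, CH2Cl2, 0 °C
Reagents that add atoms: triethylsilyl chloride (TESCl), CC[Si](Cl)(CC)CC
Why: Standard silylation of the primary alcohol; the TES ether is chosen so that it can later be removed in the presence of a secondary TBS ether.

Step 3
Reactants: 4 2-{[(triethylsilyl)oxy]methyl}cyclopent-2-en-1-one
Product: 5 (1R)-2-{[(triethylsilyl)oxy]methyl}cyclopent-2-en-1-ol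
Conditions: (S)-1-methyl-3,3-diphenyltetrahydro-1H,3H-pyrrolo[1,2-c][1,3,2]oxazaborole (20 mol %), BH3·SMe2, THF, −20 °C; MeOH quench
Reagents that add atoms: none
Why: Corey–Bakshi–Shibata reduction, in which the 2-substituted alkenyl arm takes the large-group position in the oxazaborolidine–borane complex, so 1,2-hydride delivery should set the carbinol carbon (future C7) as R.

Step 4
Reactants: 5 (1R)-2-{[(triethylsilyl)oxy]methyl}cyclopent-2-en-1-ol
Product: 6 tert-butyldimethyl{[(1R)-2-{[(triethylsilyl)oxy]methyl}cyclopent-2-en-1-yl]oxy}silane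
Conditions: TBSCl, imidazole, DMF, rt
Reagents that add atoms: tert-butyldimethylsilyl chloride (TBSCl), CC(C)(C)[Si](C)(C)Cl
Why: Standard silylation of the secondary allylic alcohol; the bulky, non-directing OTBS group is needed to steer the next step.

Step 5
Reactants: 6 tert-butyldimethyl{[(1R)-2-{[(triethylsilyl)oxy]methyl}cyclopent-2-en-1-yl]oxy}silane
Product: 7 (1R,2R,5R)-2-[(tert-butyldimethylsilyl)oxy]-1-{[(triethylsilyl)oxy]methyl}-6-oxabicyclo[3.1.0]hexane (epoxide oxygen trans to OTBS)
Conditions: mCPBA, CH2Cl2, 0 °C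
Reagents that add atoms: 3-chloroperoxybenzoic acid (mCPBA), OOC(=O)c1cccc(Cl)c1
Why: Prilezhaev epoxidation of the only alkene; with no free hydroxyl to direct it, the peracid should approach anti to the allylic OTBS group and so place the C8 oxygen trans to the C7 oxygen.

Step 6
Reactants: 7 (1R,2R,5R)-2-[(tert-butyldimethylsilyl)oxy]-1-{[(triethylsilyl)oxy]methyl}-6-oxabicyclo[3.1.0]hexane
Product: 10 (1S,5R)-5-[(tert-butyldimethylsilyl)oxy]-1-{[(triethylsilyl)oxy]methyl}cyclopent-2-en-1-ol, via hydroxy selenide 8 (not isolated), via selenoxide 9 (not isolated)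
Conditions: (PhSe)2, NaBH4, EtOH, rt→50 °C; then THF, 30% H2O2, 0 °C→rt
Reagents that add atoms: none
Why: Epoxide-to-allylic-alcohol transposition: selenolate should open the epoxide by SN2 at the less substituted carbon C9, and the selenoxide can undergo syn-elimination only towards C5 because C8 has no hydrogen, leaving the tertiary C8–OH configuration untouched.

Step 7
Reactants: 10 (1S,5R)-5-[(tert-butyldimethylsilyl)oxy]-1-{[(triethylsilyl)oxy]methyl}cyclopent-2-en-1-ol; 11 triformylmethane (present as its enol, 2-(hydroxymethylidene)propanedial)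
Product: 14 (1S,4aR,6R,7S,7aR)-6-[(tert-butyldimethylsilyl)oxy]-1,7-dihydroxy-7-{[(triethylsilyl)oxy]methyl}-1,4a,5,6,7,7a-hexahydrocyclopenta[c]pyran-4-carbaldehyde, via cyclobutanol photoadduct 12 (not isolated), via retro-aldol enol aldehyde 13 (not isolated)
Conditions: 11 (3 equiv), hν (medium-pressure Hg lamp, Vycor filter), degassed CH2Cl2, 0 °C, to partial conversion
Reagents that add atoms: none
Why: Excitation of the hydrogen-bonded enol of 11 and [2+2] photocycloaddition to the C5=C9 alkene of 10 (de Mayo reaction, the classical union of cyclopentenes with formyl-substituted 1,3-dicarbonyl enols) should form C4–C5 and C1–C9 and give cyclobutanol 12, a β-hydroxy aldehyde that cleaves its C1–C4 bond by retro-aldol to 13; the enol oxygen of one formyl group then adds to the new C1 aldehyde, so the four-membered ring C1–C9–C5–C4 is enlarged by O2 and C3 to the dihydropyran. The cyclobutane closes by stepwise [2+2] through a 1,4-biradical (cis-fused of necessity on a cyclopentene) and the pyran by 6-exo-trig hemiacetalisation. C5 and C9 are set by the face of addition: the enol should approach the face that carries only the small tertiary C8–OH (possibly guided by hydrogen bonding), anti to the C7–OTBS and C8–CH2OTES groups, which puts H5 and H9 cis to C10 and to the C7 oxygen as required. C1 is set under thermodynamic control in the mutarotating lactol (hydroxyl pseudoaxial, anomerically stabilised and trans to C8). The step needs head-to-tail regioselectivity (C4 to C5, C1 to C9); this should be secured because the gem-diformyl carbon, quaternary in 12, avoids bonding next to the quaternary C8, and no selectivity among the formyl groups is needed because the three are equivalent.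

Step 8
Reactants: 15 (S)-1-bromo-2-methylbutane; 16 carbon dioxide
Product: 18 (3S)-3-methylpentanoic acid, via Grignard reagent 17 (not isolated)
Conditions: Mg, THF, reflux; CO2, −78 °C→rt; aq. HCl
Reagents that add atoms: none
Why: Grignard carboxylation; the stereocenter is β to the carbon–magnesium bond and is not touched.

Step 9
Reactants: 14 (1S,4aR,6R,7S,7aR)-6-[(tert-butyldimethylsilyl)oxy]-1,7-dihydroxy-7-{[(triethylsilyl)oxy]methyl}-1,4a,5,6,7,7a-hexahydrocyclopenta[c]pyran-4-carbaldehyde; 18 (3S)-3-methylpentanoic acid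
Product: 19 (1R,4aR,6R,7S,7aR)-6-[(tert-butyldimethylsilyl)oxy]-4-formyl-7-hydroxy-7-{[(triethylsilyl)oxy]methyl}-1,4a,5,6,7,7a-hexahydrocyclopenta[c]pyran-1-yl (3S)-3-methylpentanoate
Conditions: DCC, 4-(dimethylamino)pyridine (10 mol %), CH2Cl2, 0 °C
Reagents that add atoms: none
Why: Steglich esterification of the lactol hydroxyl (the tertiary C8–OH is inert); acylation should occur on the predominant, less hindered lactol anomer with oxygen trans to C8, giving the C1 configuration common to 1-O-acyl iridoids.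

Step 10
Reactants: 19 (1R,4aR,6R,7S,7aR)-6-[(tert-butyldimethylsilyl)oxy]-4-formyl-7-hydroxy-7-{[(triethylsilyl)oxy]methyl}-1,4a,5,6,7,7a-hexahydrocyclopenta[c]pyran-1-yl (3S)-3-methylpentanoate
Product: 20 (1R,4aR,6R,7S,7aR)-6-[(tert-butyldimethylsilyl)oxy]-4-formyl-7-hydroxy-7-(hydroxymethyl)-1,4a,5,6,7,7a-hexahydrocyclopenta[c]pyran-1-yl (3S)-3-methylpentanoate
Conditions: HF·pyridine, pyridine, THF, 0 °C
Reagents that add atoms: none
Why: Buffered fluoride desilylation, which should cleave the primary TES ether much faster than the secondary TBS ether; the acylal and the formyl-deactivated enol ether should tolerate it.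

Step 11
Reactants: 21 (E)-4-hydroxycinnamic acid (p-coumaric acid)
Product: 23 (2E)-3-{4-[(tert-butyldimethylsilyl)oxy]phenyl}prop-2-enoic acid, via bis-silyl derivative 22 (not isolated)
Conditions: TBSCl (2.2 equiv), imidazole, DMF, rt; then AcOH–THF–H2O, rt
Reagents that add atoms: tert-butyldimethylsilyl chloride (TBSCl), CC(C)(C)[Si](C)(C)Cl
Why: Silylation of phenol and acid followed by selective hydrolysis of the far more labile silyl ester leaves the aryl silyl ether in place.

Step 12
Reactants: 20 (1R,4aR,6R,7S,7aR)-6-[(tert-butyldimethylsilyl)oxy]-4-formyl-7-hydroxy-7-(hydroxymethyl)-1,4a,5,6,7,7a-hexahydrocyclopenta[c]pyran-1-yl (3S)-3-methylpentanoate; 23 (2E)-3-{4-[(tert-butyldimethylsilyl)oxy]phenyl}prop-2-enoic acid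
Product: 24 (1R,4aR,6R,7S,7aR)-6-[(tert-butyldimethylsilyl)oxy]-7-({[(2E)-3-{4-[(tert-butyldimethylsilyl)oxy]phenyl}prop-2-enoyl]oxy}methyl)-4-formyl-7-hydroxy-1,4a,5,6,7,7a-hexahydrocyclopenta[c]pyran-1-yl (3S)-3-methylpentanoate
Conditions: DCC, 4-(dimethylamino)pyridine (10 mol %), CH2Cl2, 0 °C→rt
Reagents that add atoms: none
Why: Steglich esterification of the only free primary alcohol (C10–OH); the tertiary C8–OH should not compete.

Step 13
Reactants: 24 (1R,4aR,6R,7S,7aR)-6-[(tert-butyldimethylsilyl)oxy]-7-({[(2E)-3-{4-[(tert-butyldimethylsilyl)oxy]phenyl}prop-2-enoyl]oxy}methyl)-4-formyl-7-hydroxy-1,4a,5,6,7,7a-hexahydrocyclopenta[c]pyran-1-yl (3S)-3-methylpentanoate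
Product: 25 (1R,4aR,6R,7S,7aR)-4-formyl-6,7-dihydroxy-7-({[(2E)-3-(4-hydroxyphenyl)prop-2-enoyl]oxy}methyl)-1,4a,5,6,7,7a-hexahydrocyclopenta[c]pyran-1-yl (3S)-3-methylpentanoate
Conditions: HF·pyridine, pyridine, THF, 0 °C→rt
Reagents that add atoms: none
Why: Fluoride desilylation of the aryl and the secondary TBS ethers, done while the enol ether is still deactivated by the C4 formyl group so that the acid-sensitive final oxidation pattern never meets HF.

Step 14
Reactants: 25 (1R,4aR,6R,7S,7aR)-4-formyl-6,7-dihydroxy-7-({[(2E)-3-(4-hydroxyphenyl)prop-2-enoyl]oxy}methyl)-1,4a,5,6,7,7a-hexahydrocyclopenta[c]pyran-1-yl (3S)-3-methylpentanoate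
Product: 26 (1R,4aR,6R,7S,7aR)-6,7-dihydroxy-4-(hydroxymethyl)-7-({[(2E)-3-(4-hydroxyphenyl)prop-2-enoyl]oxy}methyl)-1,4a,5,6,7,7a-hexahydrocyclopenta[c]pyran-1-yl (3S)-3-methylpentanoate
Conditions: NaBH4, CeCl3·7H2O, MeOH–THF, −78 °C; pH 7 buffer
Reagents that add atoms: none
Why: Luche reduction should reduce the β-alkoxy enal 1,2 to the allylic alcohol (as in the reduction of 2-formyl glycals) while the acylal, the aliphatic ester and the cinnamate are left alone at −78 °C.

**Compound list**

1 | cyclopent-2-en-1-one | O=C1C=CCC1 | starting material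
2 | formaldehyde | C=O | starting material
3 | 2-(hydroxymethyl)cyclopent-2-en-1-one | O=C1CCC=C1CO | intermediate
4 | 2-{[(triethylsilyl)oxy]methyl}cyclopent-2-en-1-one | O=C1CCC=C1CO[Si](CC)(CC)CC | intermediate
5 | (1R)-2-{[(triethylsilyl)oxy]methyl}cyclopent-2-en-1-ol | O[C@@H]1CCC=C1CO[Si](CC)(CC)CC | intermediate
6 | tert-butyldimethyl{[(1R)-2-{[(triethylsilyl)oxy]methyl}cyclopent-2-en-1-yl]oxy}silane | CC(C)(C)[Si](C)(C)O[C@@H]1CCC=C1CO[Si](CC)(CC)CC | intermediate
7 | (1R,2R,5R)-2-[(tert-butyldimethylsilyl)oxy]-1-{[(triethylsilyl)oxy]methyl}-6-oxabicyclo[3.1.0]hexane | CC(C)(C)[Si](C)(C)O[C@@H]1CC[C@H]2O[C@@]12CO[Si](CC)(CC)CC | intermediate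
8 | (1S,2S,5R)-5-[(tert-butyldimethylsilyl)oxy]-2-(phenylselanyl)-1-{[(triethylsilyl)oxy]methyl}cyclopentan-1-ol (hydroxy selenide, not isolated) | CC(C)(C)[Si](C)(C)O[C@@H]1CC[C@H]([Se]c2ccccc2)[C@]1(O)CO[Si](CC)(CC)CC | intermediate
9 | selenoxide of 8 (configuration at selenium not defined, not isolated) | CC(C)(C)[Si](C)(C)O[C@@H]1CC[C@H]([Se](=O)c2ccccc2)[C@]1(O)CO[Si](CC)(CC)CC | intermediate
10 | (1S,5R)-5-[(tert-butyldimethylsilyl)oxy]-1-{[(triethylsilyl)oxy]methyl}cyclopent-2-en-1-ol | C1=C[C@](O)(CO[Si](CC)(CC)CC)[C@H](O[Si](C)(C)C(C)(C)C)C1 | intermediate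
11 | triformylmethane (enol form, 2-(hydroxymethylidene)propanedial) | OC=C(C=O)C=O | starting material
12 | cis-fused 3-[(tert-butyldimethylsilyl)oxy]-2,7-dihydroxy-2-{[(triethylsilyl)oxy]methyl}bicyclo[3.2.0]heptane-6,6-dicarbaldehyde (cyclobutanol photoadduct; C7 carbinol configuration not controlled, not isolated) | OC1C(C=O)(C=O)[C@@H]2C[C@@H](O[Si](C)(C)C(C)(C)C)[C@@](O)(CO[Si](CC)(CC)CC)[C@H]12 | intermediate
13 | retro-aldol enol aldehyde: cyclopentanecarbaldehyde bearing the 1,1-diformylmethyl group as its enol on the adjacent carbon (not isolated) | OC=C(C=O)[C@@H]1C[C@@H](O[Si](C)(C)C(C)(C)C)[C@@](O)(CO[Si](CC)(CC)CC)[C@@H]1C=O | intermediate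
14 | (1S,4aR,6R,7S,7aR)-6-[(tert-butyldimethylsilyl)oxy]-1,7-dihydroxy-7-{[(triethylsilyl)oxy]methyl}-1,4a,5,6,7,7a-hexahydrocyclopenta[c]pyran-4-carbaldehyde | O[C@H]1OC=C(C=O)[C@@H]2C[C@@H](O[Si](C)(C)C(C)(C)C)[C@@](O)(CO[Si](CC)(CC)CC)[C@H]12 | intermediate
15 | (S)-1-bromo-2-methylbutane | CC[C@H](C)CBr | starting material
16 | carbon dioxide | O=C=O | starting material
17 | [(2S)-2-methylbutyl]magnesium bromide (not isolated) | CC[C@H](C)C[Mg]Br | intermediate
18 | (3S)-3-methylpentanoic acid | CC[C@H](C)CC(=O)O | intermediate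
19 | (1R,4aR,6R,7S,7aR)-6-[(tert-butyldimethylsilyl)oxy]-4-formyl-7-hydroxy-7-{[(triethylsilyl)oxy]methyl}-1,4a,5,6,7,7a-hexahydrocyclopenta[c]pyran-1-yl (3S)-3-methylpentanoate | CC[C@H](C)CC(=O)O[C@H]1OC=C(C=O)[C@@H]2C[C@@H](O[Si](C)(C)C(C)(C)C)[C@@](O)(CO[Si](CC)(CC)CC)[C@H]12 | intermediate
20 | (1R,4aR,6R,7S,7aR)-6-[(tert-butyldimethylsilyl)oxy]-4-formyl-7-hydroxy-7-(hydroxymethyl)-1,4a,5,6,7,7a-hexahydrocyclopenta[c]pyran-1-yl (3S)-3-methylpentanoate | CC[C@H](C)CC(=O)O[C@H]1OC=C(C=O)[C@@H]2C[C@@H](O[Si](C)(C)C(C)(C)C)[C@@](O)(CO)[C@H]12 | intermediate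
21 | (E)-4-hydroxycinnamic acid (p-coumaric acid) | O=C(O)/C=C/c1ccc(O)cc1 | starting material
22 | tert-butyldimethylsilyl (2E)-3-{4-[(tert-butyldimethylsilyl)oxy]phenyl}prop-2-enoate (not isolated) | CC(C)(C)[Si](C)(C)OC(=O)/C=C/c1ccc(O[Si](C)(C)C(C)(C)C)cc1 | intermediate
23 | (2E)-3-{4-[(tert-butyldimethylsilyl)oxy]phenyl}prop-2-enoic acid | O=C(O)/C=C/c1ccc(O[Si](C)(C)C(C)(C)C)cc1 | intermediate
24 | (1R,4aR,6R,7S,7aR)-6-[(tert-butyldimethylsilyl)oxy]-7-({[(2E)-3-{4-[(tert-butyldimethylsilyl)oxy]phenyl}prop-2-enoyl]oxy}methyl)-4-formyl-7-hydroxy-1,4a,5,6,7,7a-hexahydrocyclopenta[c]pyran-1-yl (3S)-3-methylpentanoate | CC[C@H](C)CC(=O)O[C@H]1OC=C(C=O)[C@@H]2C[C@@H](O[Si](C)(C)C(C)(C)C)[C@@](O)(COC(=O)/C=C/c3ccc(O[Si](C)(C)C(C)(C)C)cc3)[C@H]12 | intermediate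
25 | (1R,4aR,6R,7S,7aR)-4-formyl-6,7-dihydroxy-7-({[(2E)-3-(4-hydroxyphenyl)prop-2-enoyl]oxy}methyl)-1,4a,5,6,7,7a-hexahydrocyclopenta[c]pyran-1-yl (3S)-3-methylpentanoate | CC[C@H](C)CC(=O)O[C@H]1OC=C(C=O)[C@@H]2C[C@@H](O)[C@@](O)(COC(=O)/C=C/c3ccc(O)cc3)[C@H]12 | intermediate
26 | (1R,4aR,6R,7S,7aR)-6,7-dihydroxy-4-(hydroxymethyl)-7-({[(2E)-3-(4-hydroxyphenyl)prop-2-enoyl]oxy}methyl)-1,4a,5,6,7,7a-hexahydrocyclopenta[c]pyran-1-yl (3S)-3-methylpentanoate | CC[C@H](C)CC(=O)O[C@H]1OC=C(CO)[C@@H]2C[C@@H](O)[C@@](O)(COC(=O)/C=C/c3ccc(O)cc3)[C@H]12 | target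

**Step count and risks**

Total step count: 14. Longest linear sequence: 12 steps (steps 1–7, 9, 10, 12, 13 and 14, from cyclopent-2-en-1-one).

Steps most likely to fail:

1. Step 7. Regio- or facial selectivity of the photocycloaddition may erode, the product enal chromophore may undergo secondary photoreaction, or the acidic tricarbonyl partner may ionise the tertiary allylic alcohol. The fallback sets out from 10 and comes back at 14. Irradiation of 10 with commercial ethyl 2-formyl-3-oxopropanoate (a less acidic partner of the best-precedented type, whose β-alkoxyacrylate product absorbs at shorter wavelength) should lead through the cyclobutanol photoadduct F1 and the retro-aldol enol aldehyde F2, neither isolated, to the ethyl ester lactol F3. Reduction with i-Bu2AlH (excess, CH2Cl2, −78 °C), with the lactol held as its aluminium lactolate, should give the C11 allylic alcohol lactol F4. MnO2 (CH2Cl2, rt) should then oxidise only the allylic alcohol to the enal and return 14.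

2. Step 9. Acylation may proceed through the wrong lactol anomer, because the two anomers equilibrate under the DMAP-catalysed conditions and the C1 configuration then depends on their relative rates. The fallback sets out from 14 and 18 and comes back at 19. Acid 18 is converted with oxalyl chloride (cat. DMF, CH2Cl2) into (3S)-3-methylpentanoyl chloride F5. Lactol 14 is deprotonated with LiN(SiMe3)2 (1.0 equiv, THF, −78 °C) to the lithium lactolate F6, which is trapped at −78 °C with F5 before mutarotation. The configuration of the predominant lactol anomer is thus transferred to 19 instead of being selected kinetically.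

3. Step 14. In the unprotected polyol, basic borohydride or the cerium Lewis acid may cause loss or migration of the C1 acyl group, or solvolytic addition to the enol ether once the deactivating formyl group is gone. The fallback sets out from 24 and comes back at 26, with the order of reduction and deprotection exchanged. The formyl group of 24 is reduced under aprotic conditions with LiAlH(OtBu)3 (THF, −78 °C), which leaves esters alone, to the bis-silylated C11 alcohol F7. Both silyl ethers are then removed last with acetic acid-buffered Bu4NF (THF, 0 °C) to give 26.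

**Further compounds**

F1 | step 7 | ethyl cis-fused 3-[(tert-butyldimethylsilyl)oxy]-6-formyl-2,7-dihydroxy-2-{[(triethylsilyl)oxy]methyl}bicyclo[3.2.0]heptane-6-carboxylate (cyclobutanol photoadduct; C6 and C7 configurations not controlled) | OC1C(C=O)(C(=O)OCC)[C@@H]2C[C@@H](O[Si](C)(C)C(C)(C)C)[C@@](O)(CO[Si](CC)(CC)CC)[C@H]12
F2 | step 7 | retro-aldol enol aldehyde (ethyl 2-substituted 3-hydroxyprop-2-enoate on the cyclopentanecarbaldehyde) | OC=C(C(=O)OCC)[C@@H]1C[C@@H](O[Si](C)(C)C(C)(C)C)[C@@](O)(CO[Si](CC)(CC)CC)[C@@H]1C=O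
F3 | step 7 | ethyl (1S,4aR,6R,7S,7aR)-6-[(tert-butyldimethylsilyl)oxy]-1,7-dihydroxy-7-{[(triethylsilyl)oxy]methyl}-1,4a,5,6,7,7a-hexahydrocyclopenta[c]pyran-4-carboxylate | O[C@H]1OC=C(C(=O)OCC)[C@@H]2C[C@@H](O[Si](C)(C)C(C)(C)C)[C@@](O)(CO[Si](CC)(CC)CC)[C@H]12
F4 | step 7 | (1S,4aR,6R,7S,7aR)-6-[(tert-butyldimethylsilyl)oxy]-4-(hydroxymethyl)-7-{[(triethylsilyl)oxy]methyl}-1,4a,5,6,7,7a-hexahydrocyclopenta[c]pyran-1,7-diol | O[C@H]1OC=C(CO)[C@@H]2C[C@@H](O[Si](C)(C)C(C)(C)C)[C@@](O)(CO[Si](CC)(CC)CC)[C@H]12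
F5 | step 9 | (3S)-3-methylpentanoyl chloride | CC[C@H](C)CC(=O)Cl
F6 | step 9 | lithium lactolate of 14 | [Li+].[O-][C@H]1OC=C(C=O)[C@@H]2C[C@@H](O[Si](C)(C)C(C)(C)C)[C@@](O)(CO[Si](CC)(CC)CC)[C@H]12
F7 | step 14 | (1R,4aR,6R,7S,7aR)-6-[(tert-butyldimethylsilyl)oxy]-7-({[(2E)-3-{4-[(tert-butyldimethylsilyl)oxy]phenyl}prop-2-enoyl]oxy}methyl)-7-hydroxy-4-(hydroxymethyl)-1,4a,5,6,7,7a-hexahydrocyclopenta[c]pyran-1-yl (3S)-3-methylpentanoate | CC[C@H](C)CC(=O)O[C@H]1OC=C(CO)[C@@H]2C[C@@H](O[Si](C)(C)C(C)(C)C)[C@@](O)(COC(=O)/C=C/c3ccc(O[Si](C)(C)C(C)(C)C)cc3)[C@H]12
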